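**Plan**

- Retrosynthetic cuts, in order: the top 3‑O‑galloyl ester; the top C4–C4a bond (ring C of the top unit); the top C4–mid C8 bond (an alkenyl–aryl bond); the top C2–O1 aryl ether bond; the mid C4–bottom C6 interflavan bond; the mid 3‑O‑galloyl ester.
- Enabling feature: top C4 carries two aryl groups and stands anti to the oxygen on C3, and top C4a is an ortho carbon of a phloroglucinol‑type aryl ether (O1–C8a) whose second ortho carbon (the later C8) is identical by symmetry. Ring C of the top unit can therefore be closed by arene attack on a trans C3–C4 epoxide already attached to mid C8.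
- Forward order: benzylated (−)‑epicatechin is galloylated, iodinated at C8 and activated at C4, then joined to a benzylated 8‑bromocatechin (C6 nucleophile) to give the 4β→6 dimer. The C2–C3–C4 chain with ring B and the ring‑A ether is made separately and attached at mid C8 by Suzuki coupling. Epoxidation, closure of top ring C, galloylation and global hydrogenolysis follow.
- Stereochemistry: bottom C2/C3 and mid C2/C3 come from (+)‑catechin and (−)‑epicatechin; mid C4 from attack anti to the 3‑O‑galloyl group; top C2 from iridium‑catalysed asymmetric allylic etherification; top C3 from Shi epoxidation with the L‑fructose‑derived ketone; top C4 by inversion in the ring closure.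

Key step: step 16

Assumption: in the iridium‑catalysed allylic etherification the (Sa,Sc,Sc) phosphoramidite is taken to give the (S)‑branched ether; if the opposite sense is found, its enantiomer is used and nothing else changes.
Assumption: 3,5‑bis(benzyloxy)phenol, 3,4‑bis(benzyloxy)benzaldehyde, 3,4,5‑tris(benzyloxy)benzoic acid and the L‑fructose‑derived Shi ketone are bought.

**Route**

Step 1
Reactants: 1 (+)-catechin
Product: 2 5,7,3′,4′-tetra-O-benzyl-(+)-catechin
Conditions: BnBr (4.4 equiv), K2CO3, DMF, 0 °C → rt, N2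
Reagents that add atoms: benzyl bromide, BrCc1ccccc1
Why: Williamson etherification with carbonate base alkylates the four phenols only and leaves the secondary alcohol and both stereocentres untouched.

Step 2
Reactants: 2 5,7,3′,4′-tetra-O-benzyl-(+)-catechin
Product: 3 8-bromo-5,7,3′,4′-tetra-O-benzyl-(+)-catechin
Conditions: NBS (1.0 equiv), CH2Cl2, −78 °C → rt
Reagents that add atoms: N-bromosuccinimide, O=C1CCC(=O)N1Br
Why: Electrophilic aromatic bromination of ring A goes to C8, the less hindered of the two free phloroglucinol-type positions, which leaves C6 as the only nucleophilic carbon of ring A.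

Step 3
Reactants: 3 8-bromo-5,7,3′,4′-tetra-O-benzyl-(+)-catechin
Product: 4 8-bromo-3,5,7,3′,4′-penta-O-benzyl-(+)-catechin
Conditions: NaH, BnBr, Bu4NI (cat.), DMF, 0 °C → rt
Reagents that add atoms: benzyl bromide, BrCc1ccccc1
Why: Williamson etherification of the 3-hydroxyl, so that the bottom unit offers no free hydroxyl when the top unit is galloylated.

Step 4
Reactants: 5 (−)-epicatechin
Product: 6 5,7,3′,4′-tetra-O-benzyl-(−)-epicatechin
Conditions: BnBr (4.4 equiv), K2CO3, DMF, 0 °C → rt, N2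
Reagents that add atoms: benzyl bromide, BrCc1ccccc1
Why: Williamson etherification of the four phenols under mild carbonate conditions, which should leave the 3-hydroxyl free and the 2,3-cis centres unchanged.

Step 5
Reactants: 6 5,7,3′,4′-tetra-O-benzyl-(−)-epicatechin and 7 3,4,5-tris(benzyloxy)benzoic acid
Product: 8 5,7,3′,4′-tetra-O-benzyl-(−)-epicatechin 3-O-(3,4,5-tri-O-benzylgallate)
Conditions: DCC, DMAP, CH2Cl2, rt
Reagents that add atoms: none
Why: Steglich esterification (carbodiimide activation with DMAP as acyl-transfer catalyst) of the only free hydroxyl, the established way to benzylated epicatechin gallate, which does not touch C2 or C3.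

Step 6
Reactants: 8 hepta-O-benzyl epicatechin gallate
Product: 9 8-iodo-5,7,3′,4′-tetra-O-benzyl-(−)-epicatechin 3-O-(3,4,5-tri-O-benzylgallate)
Conditions: NIS (1.05 equiv), CH2Cl2, 0 °C, dark
Reagents that add atoms: N-iodosuccinimide, O=C1CCC(=O)N1I
Why: Electrophilic aromatic iodination of ring A at C8, with the same site preference as the NBS bromination of benzylated flavan-3-ols; the iodine serves as a block against self-condensation and later as the cross-coupling handle.

Step 7
Reactants: 9 8-iodo hepta-O-benzyl epicatechin gallate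
Product: 10 (2R,3R,4S)-4β-(2-ethoxyethoxy)-8-iodo-5,7,3′,4′-tetra-O-benzylepicatechin 3-O-(3,4,5-tri-O-benzylgallate)
Conditions: DDQ (2 equiv), 2-ethoxyethanol (5 equiv), CH2Cl2, rt
Reagents that add atoms: 2-ethoxyethanol, CCOCCO
Why: DDQ benzylic oxidation abstracts hydride from C4 and the alcohol traps the ring-A-stabilised cation anti to the 3-acyloxy group to give the 4β ether; this centre is ionised again in the next step, so its configuration is not critical.

Step 8
Reactants: 10 4β-(2-ethoxyethoxy)-8-iodo electrophile and 4 8-bromo-penta-O-benzylcatechin (3 equiv)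
Product: 11 [5,7,3′,4′-tetra-O-benzyl-8-iodo-3-O-(3,4,5-tri-O-benzylgalloyl)epicatechin]-(4β→6)-[3,5,7,3′,4′-penta-O-benzyl-8-bromocatechin]
Conditions: TMSOTf (0.2 equiv), CH2Cl2, −78 → −40 °C; Et3N quench; excess 4 recovered
Reagents that add atoms: none
Why: Lewis-acid-promoted flavan C4 Friedel–Crafts coupling, in which the C4 cation is attacked by the only free ring-A carbon of 4 (C6) anti to the 3-O-galloyl and 2-aryl groups, setting mid C4 as 4β, while the C8 iodine of 10 prevents self-condensation.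

Step 9
Reactants: 12 3,4-bis(benzyloxy)benzaldehyde
Product: 13 ethyl (E)-3-[3,4-bis(benzyloxy)phenyl]acrylate
Conditions: Ph3P=CHCO2Et, toluene, 80 °C
Reagents that add atoms: ethyl (triphenylphosphoranylidene)acetate, CCOC(=O)C=P(c1ccccc1)(c1ccccc1)c1ccccc1
Why: Wittig olefination with a stabilised ylide gives the E-cinnamate.

Step 10
Reactants: 13 ethyl (E)-3-[3,4-bis(benzyloxy)phenyl]acrylate
Product: 14 (E)-3-[3,4-bis(benzyloxy)phenyl]prop-2-en-1-ol
Conditions: iBu2AlH (2.2 equiv), CH2Cl2, −78 °C; aq. potassium sodium tartrate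
Reagents that add atoms: none
Why: iBu2AlH reduces the enoate by 1,2-addition to the allylic alcohol without touching the alkene or the benzyl ethers.

Step 11
Reactants: 14 (E)-3-[3,4-bis(benzyloxy)phenyl]prop-2-en-1-ol
Product: 15 (E)-3-[3,4-bis(benzyloxy)phenyl]allyl methyl carbonate
Conditions: ClCO2Me, pyridine, CH2Cl2, 0 °C
Reagents that add atoms: methyl chloroformate, COC(=O)Cl
Why: O-acylation of the primary allylic alcohol gives the carbonate leaving group needed for allyliridium formation.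

Step 12
Reactants: 15 (E)-3-[3,4-bis(benzyloxy)phenyl]allyl methyl carbonate and 16 3,5-bis(benzyloxy)phenol
Product: 18 (S)-1-[3,4-bis(benzyloxy)phenyl]prop-2-en-1-yl 3,5-bis(benzyloxy)phenyl ether, via lithium 3,5-bis(benzyloxy)phenoxide 17 (not isolated)
Conditions: 16, n-BuLi, THF, 0 °C; then 15, [Ir(cod)Cl]2 (2 mol%), (Sa,Sc,Sc)-O,O′-(1,1′-binaphthyl-2,2′-diyl) N,N-bis(1-phenylethyl)phosphoramidite (4 mol%), THF, 50 °C
Reagents that add atoms: none
Why: Iridium-catalysed asymmetric allylic etherification of a cinnamyl carbonate with an alkali phenoxide, in which the phenoxide oxygen attacks the aryl-substituted terminus of the allyliridium intermediate and the phosphoramidite sets the future top C2 as S.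

Step 13
Reactants: 18 (S)-allyl aryl ether
Product: 19 pinacol (1E,3S)-3-[3,4-bis(benzyloxy)phenyl]-3-[3,5-bis(benzyloxy)phenoxy]prop-1-en-1-ylboronate
Conditions: vinylboronic acid pinacol ester (3 equiv), second-generation Grubbs catalyst (H2IMes)(PCy3)Cl2Ru=CHPh (5 mol%), 1,4-benzoquinone (10 mol%), CH2Cl2, 40 °C
Reagents that add atoms: vinylboronic acid pinacol ester, C=CB1OC(C)(C)C(C)(C)O1
Why: Olefin cross-metathesis with a vinylboronate gives the E-alkenylboronate under thermodynamic control and leaves the allylic stereocentre alone, benzoquinone suppressing alkene migration.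

Step 14
Reactants: 11 iodo/bromo dimer and 19 (1E,3S)-alkenylboronate (1.5 equiv)
Product: 20 dimer 11 in which the iodine at mid C8 is replaced by the (1E,3S)-3-[3,4-bis(benzyloxy)phenyl]-3-[3,5-bis(benzyloxy)phenoxy]prop-1-en-1-yl group
Conditions: Pd(dppf)Cl2 (10 mol%), aq. K3PO4, THF, 45 °C
Reagents that add atoms: none
Why: Suzuki–Miyaura coupling in which zerovalent palladium inserts into the C–I bond much faster than into the hindered, electron-rich C–Br bond and the E geometry of the boronate is retained.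

Step 15
Reactants: 20 (E)-alkene
Product: 21 trans-epoxide of 20 (oxirane on the former alkene; future top C2 R, C3 R, C4 S; the C2 descriptor changes from 20 only through the priority rules)
Conditions: L-fructose-derived Shi ketone (1.0 equiv), KHSO5 (as 2KHSO5·KHSO4·K2SO4), K2CO3, Bu4NHSO4, aq. Na2B4O7/Na2EDTA buffer (pH 10.5), DMM–MeCN–dioxane, 0 °C; cold basic work-up, filtration through Et3N-deactivated silica, used at once
Reagents that add atoms: potassium peroxymonosulfate, [K+].[O-]S(=O)(=O)OO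
Why: Shi asymmetric epoxidation, in which the dioxirane of the L-fructose-derived ketone delivers oxygen through the spiro transition state to the face that gives the (S,S)-type trans-epoxide (here C3 R, C4 S), the concerted syn addition keeping the trans geometry and the high pH sparing the acid-labile product.

Step 16
Reactants: 21 trans-epoxide
Product: 22 [5,7,3′,4′-tetra-O-benzylepicatechin]-(4β→8)-[5,7,3′,4′-tetra-O-benzyl-3-O-(3,4,5-tri-O-benzylgalloyl)epicatechin]-(4β→6)-[3,5,7,3′,4′-penta-O-benzyl-8-bromocatechin], top 3-OH free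
Conditions: BF3·OEt2 (0.3 equiv), CH2Cl2, −78 °C; Et3N, then aq. NaHCO3
Reagents that add atoms: none
Why: BF3 binds the oxirane oxygen and lengthens the C4–O bond, whose developing charge is carried by the trioxygenated mid ring A; an ortho carbon of the 3,5-dibenzyloxyphenyl ether then attacks C4 from the side opposite the leaving oxygen and re-aromatises, an intramolecular Friedel–Crafts epoxy-arene cyclisation of the kind known for trans-3-aryl glycidyl aryl ethers giving trans-4-arylchroman-3-ols. Top ring C closes in the 6-endo-tet mode at C4 and not by 5-exo attack at C3, because only C4 is benzylic. The new centre C4 is set by inversion of the epoxide carbon, so the (3R,4S)-trans-epoxide gives the 3,4-trans (4β, 4R) arrangement, while C2 (from step 12) and C3 (from step 15) pass through unchanged and end 2,3-cis. If the opening instead runs through a free benzylic cation, allylic 1,3-strain between the ortho substituents of mid ring A and the groups on C3 should still hold the tethered arene and the C3 oxygen on opposite faces, so the same 3,4-trans product is expected. The step needs 6-endo over 5-exo closure, arene capture over 1,2-hydride shift to a ketone, and survival of the acid-labile mid–bottom interflavan bond; these are secured by the benzylic bias, by the proximity and high nucleophilicity of the phloroglucinol-type ring, and by substoichiometric Lewis acid at −78 °C. The two ortho carbons of the aryl ether are equivalent, so one ring-closed product should form and the only hydroxyl released is the top 3-OH.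

Step 17
Reactants: 22 trimer with free top 3-OH and 7 3,4,5-tris(benzyloxy)benzoic acid
Product: 23 top 3-O-(3,4,5-tri-O-benzylgalloyl) ester of 22 (fully benzylated 8-bromo trimer digallate)
Conditions: DCC, DMAP, CH2Cl2, rt
Reagents that add atoms: none
Why: Steglich esterification of the single free hydroxyl, a reaction type established for 3-O-galloylation of benzylated procyanidins.

Step 18
Reactants: 23 fully benzylated 8-bromo trimer digallate
Product: 24 (−)-epicatechin-3-O-gallate-(4β→8)-(−)-epicatechin-3-O-gallate-(4β→6)-(+)-catechin (CNP0154615.1)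
Conditions: H2 (1 atm), Pd(OH)2/C, Et3N (1.5 equiv), THF–MeOH–H2O, rt; filtration under N2, Sephadex LH-20
Reagents that add atoms: none
Why: Heterogeneous palladium-catalysed hydrogenolysis cleaves all nineteen benzyl ethers and the aryl C–Br bond, Et3N trapping HBr, while the gallate esters, the interflavan bonds and all stereocentres should be untouched.

**Compound list**

1 | (+)-catechin | O[C@H]1Cc2c(O)cc(O)cc2O[C@@H]1c1ccc(O)c(O)c1 | starting material
2 | 5,7,3′,4′-tetra-O-benzyl-(+)-catechin | O[C@H]1Cc2c(OCc9ccccc9)cc(OCc9ccccc9)cc2O[C@@H]1c1ccc(OCc9ccccc9)c(OCc9ccccc9)c1 | intermediate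
3 | 8-bromo-5,7,3′,4′-tetra-O-benzyl-(+)-catechin | O[C@H]1Cc2c(OCc9ccccc9)cc(OCc9ccccc9)c(Br)c2O[C@@H]1c1ccc(OCc9ccccc9)c(OCc9ccccc9)c1 | intermediate
4 | 8-bromo-3,5,7,3′,4′-penta-O-benzyl-(+)-catechin | c9ccccc9CO[C@H]1Cc2c(OCc9ccccc9)cc(OCc9ccccc9)c(Br)c2O[C@@H]1c1ccc(OCc9ccccc9)c(OCc9ccccc9)c1 | intermediate
5 | (−)-epicatechin | O[C@@H]1Cc2c(O)cc(O)cc2O[C@@H]1c1ccc(O)c(O)c1 | starting material
6 | 5,7,3′,4′-tetra-O-benzyl-(−)-epicatechin | O[C@@H]1Cc2c(OCc9ccccc9)cc(OCc9ccccc9)cc2O[C@@H]1c1ccc(OCc9ccccc9)c(OCc9ccccc9)c1 | intermediate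
7 | 3,4,5-tris(benzyloxy)benzoic acid | OC(=O)c1cc(OCc9ccccc9)c(OCc9ccccc9)c(OCc9ccccc9)c1 | starting material
8 | 5,7,3′,4′-tetra-O-benzyl-(−)-epicatechin 3-O-(3,4,5-tri-O-benzylgallate) | O=C(O[C@@H]1Cc2c(OCc9ccccc9)cc(OCc9ccccc9)cc2O[C@@H]1c1ccc(OCc9ccccc9)c(OCc9ccccc9)c1)c1cc(OCc9ccccc9)c(OCc9ccccc9)c(OCc9ccccc9)c1 | intermediate
9 | 8-iodo-5,7,3′,4′-tetra-O-benzyl-(−)-epicatechin 3-O-(3,4,5-tri-O-benzylgallate) | O=C(O[C@@H]1Cc2c(OCc9ccccc9)cc(OCc9ccccc9)c(I)c2O[C@@H]1c1ccc(OCc9ccccc9)c(OCc9ccccc9)c1)c1cc(OCc9ccccc9)c(OCc9ccccc9)c(OCc9ccccc9)c1 | intermediate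
10 | (2R,3R,4S)-4β-(2-ethoxyethoxy)-8-iodo-5,7,3′,4′-tetra-O-benzylepicatechin 3-O-(3,4,5-tri-O-benzylgallate) | Ic1c(OCc9ccccc9)cc(OCc9ccccc9)c2c1O[C@H](c8ccc(OCc9ccccc9)c(OCc9ccccc9)c8)[C@H](OC(=O)c7cc(OCc9ccccc9)c(OCc9ccccc9)c(OCc9ccccc9)c7)[C@H]2OCCOCC | intermediate
11 | [5,7,3′,4′-tetra-O-benzyl-8-iodo-3-O-(3,4,5-tri-O-benzylgalloyl)epicatechin]-(4β→6)-[3,5,7,3′,4′-penta-O-benzyl-8-bromocatechin] | Ic1c(OCc9ccccc9)cc(OCc9ccccc9)c2c1O[C@H](c8ccc(OCc9ccccc9)c(OCc9ccccc9)c8)[C@H](OC(=O)c7cc(OCc9ccccc9)c(OCc9ccccc9)c(OCc9ccccc9)c7)[C@H]2c1c(OCc9ccccc9)c(Br)c2O[C@H](c8ccc(OCc9ccccc9)c(OCc9ccccc9)c8)[C@@H](OCc9ccccc9)Cc2c1OCc9ccccc9 | intermediate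
12 | 3,4-bis(benzyloxy)benzaldehyde | O=Cc1ccc(OCc9ccccc9)c(OCc9ccccc9)c1 | starting material
13 | ethyl (E)-3-[3,4-bis(benzyloxy)phenyl]acrylate | CCOC(=O)/C=C/c1ccc(OCc9ccccc9)c(OCc9ccccc9)c1 | intermediate
14 | (E)-3-[3,4-bis(benzyloxy)phenyl]prop-2-en-1-ol | OC/C=C/c1ccc(OCc9ccccc9)c(OCc9ccccc9)c1 | intermediate
15 | (E)-3-[3,4-bis(benzyloxy)phenyl]allyl methyl carbonate | COC(=O)OC/C=C/c1ccc(OCc9ccccc9)c(OCc9ccccc9)c1 | intermediate
16 | 3,5-bis(benzyloxy)phenol | Oc1cc(OCc9ccccc9)cc(OCc9ccccc9)c1 | starting material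
17 | lithium 3,5-bis(benzyloxy)phenoxide | [Li+].[O-]c1cc(OCc9ccccc9)cc(OCc9ccccc9)c1 | intermediate
18 | (S)-1-[3,4-bis(benzyloxy)phenyl]prop-2-en-1-yl 3,5-bis(benzyloxy)phenyl ether | c9ccccc9COc1cc(OCc9ccccc9)cc(c1)O[C@H](c8ccc(OCc9ccccc9)c(OCc9ccccc9)c8)C=C | intermediate
19 | pinacol (1E,3S)-3-[3,4-bis(benzyloxy)phenyl]-3-[3,5-bis(benzyloxy)phenoxy]prop-1-en-1-ylboronate | c9ccccc9COc1cc(OCc9ccccc9)cc(c1)O[C@H](c8ccc(OCc9ccccc9)c(OCc9ccccc9)c8)/C=C/B1OC(C)(C)C(C)(C)O1 | intermediate
20 | mid–bottom dimer carrying at mid C8 the (1E,3S)-3-[3,4-bis(benzyloxy)phenyl]-3-[3,5-bis(benzyloxy)phenoxy]prop-1-en-1-yl group | c9ccccc9COc1cc(OCc9ccccc9)cc(c1)O[C@H](c8ccc(OCc9ccccc9)c(OCc9ccccc9)c8)/C=C/c1c(OCc9ccccc9)cc(OCc9ccccc9)c2c1O[C@H](c8ccc(OCc9ccccc9)c(OCc9ccccc9)c8)[C@H](OC(=O)c7cc(OCc9ccccc9)c(OCc9ccccc9)c(OCc9ccccc9)c7)[C@H]2c1c(OCc9ccccc9)c(Br)c2O[C@H](c8ccc(OCc9ccccc9)c(OCc9ccccc9)c8)[C@@H](OCc9ccccc9)Cc2c1OCc9ccccc9 | intermediate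
21 | trans-epoxide of 20 (future top C2 R, C3 R, C4 S) | c9ccccc9COc1cc(OCc9ccccc9)cc(c1)O[C@H](c8ccc(OCc9ccccc9)c(OCc9ccccc9)c8)[C@@H]3O[C@H]3c1c(OCc9ccccc9)cc(OCc9ccccc9)c2c1O[C@H](c8ccc(OCc9ccccc9)c(OCc9ccccc9)c8)[C@H](OC(=O)c7cc(OCc9ccccc9)c(OCc9ccccc9)c(OCc9ccccc9)c7)[C@H]2c1c(OCc9ccccc9)c(Br)c2O[C@H](c8ccc(OCc9ccccc9)c(OCc9ccccc9)c8)[C@@H](OCc9ccccc9)Cc2c1OCc9ccccc9 | intermediate
22 | [5,7,3′,4′-tetra-O-benzylepicatechin]-(4β→8)-[5,7,3′,4′-tetra-O-benzyl-3-O-(3,4,5-tri-O-benzylgalloyl)epicatechin]-(4β→6)-[3,5,7,3′,4′-penta-O-benzyl-8-bromocatechin] | c9ccccc9COc1cc(OCc9ccccc9)c2c(c1)O[C@H](c8ccc(OCc9ccccc9)c(OCc9ccccc9)c8)[C@H](O)[C@H]2c1c(OCc9ccccc9)cc(OCc9ccccc9)c2c1O[C@H](c8ccc(OCc9ccccc9)c(OCc9ccccc9)c8)[C@H](OC(=O)c7cc(OCc9ccccc9)c(OCc9ccccc9)c(OCc9ccccc9)c7)[C@H]2c1c(OCc9ccccc9)c(Br)c2O[C@H](c8ccc(OCc9ccccc9)c(OCc9ccccc9)c8)[C@@H](OCc9ccccc9)Cc2c1OCc9ccccc9 | intermediate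
23 | top 3-O-(3,4,5-tri-O-benzylgalloyl) ester of 22 | c9ccccc9COc1cc(OCc9ccccc9)c2c(c1)O[C@H](c8ccc(OCc9ccccc9)c(OCc9ccccc9)c8)[C@H](OC(=O)c7cc(OCc9ccccc9)c(OCc9ccccc9)c(OCc9ccccc9)c7)[C@H]2c1c(OCc9ccccc9)cc(OCc9ccccc9)c2c1O[C@H](c8ccc(OCc9ccccc9)c(OCc9ccccc9)c8)[C@H](OC(=O)c7cc(OCc9ccccc9)c(OCc9ccccc9)c(OCc9ccccc9)c7)[C@H]2c1c(OCc9ccccc9)c(Br)c2O[C@H](c8ccc(OCc9ccccc9)c(OCc9ccccc9)c8)[C@@H](OCc9ccccc9)Cc2c1OCc9ccccc9 | intermediate
24 | (−)-epicatechin-3-O-gallate-(4β→8)-(−)-epicatechin-3-O-gallate-(4β→6)-(+)-catechin | O=C(O[C@@H]1[C@@H](c2c(O)cc(O)c3c2O[C@H](c2ccc(O)c(O)c2)[C@H](OC(=O)c2cc(O)c(O)c(O)c2)[C@H]3c2c(O)cc3c(c2O)C[C@H](O)[C@@H](c2ccc(O)c(O)c2)O3)c2c(O)cc(O)cc2O[C@@H]1c1ccc(O)c(O)c1)c1cc(O)c(O)c(O)c1 | target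

**Count and risks**

Total step count: 18. Longest linear sequence: 10 steps (steps 4, 5, 6, 7, 8, 14, 15, 16, 17, 18, from 5 to 24; the branch from 12 through steps 9 to 13 and then 14 to 18 is equally long).

Steps most likely to fail:

1. Step 15 (Shi epoxidation). The ketone may not override the facial bias of the neighbouring allylic centre. The very lipophilic substrate may transfer poorly in the two-phase medium. The epoxide, which sits on a trioxygenated benzylic carbon, may ionise during reaction or work-up. Fallback: setting out from 20, a homogeneous asymmetric dihydroxylation (OsO4 and (DHQ)2PHAL in stoichiometric amounts, CH2Cl2, −78 °C, then aq. Na2SO3) should give the syn-3,4-diol F1 with C3 in the required R configuration. A catalytic amount of TMSOTf in CH2Cl2 at −78 °C should then ionise only the benzylic C4 hydroxyl, and the tethered phenoxy ring should close ring C on the cation, forming the same C4–C4a bond with 3,4-trans control by allylic strain. The fallback rejoins the route at 22.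

2. Step 14 (Suzuki coupling). Zerovalent palladium may ionise the allylic aryl ether, with loss of the phenoxide or scrambling of the C2 centre. Transmetalation at the di-ortho-substituted arylpalladium may be slow. Insertion into the C–Br bond may compete. Fallback: setting out from 11, vinylation with potassium vinyltrifluoroborate (Pd(dppf)Cl2, Cs2CO3, THF–H2O), with no allylic ether present, should give the 8-vinyl dimer F2. Olefin cross-metathesis of F2 with allyl ether 18 (second-generation Grubbs catalyst, CH2Cl2, 40 °C) then builds the E-alkene without palladium ever meeting the allylic ether. The fallback rejoins the route at 20.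

3. Step 16 (epoxy-arene ring closure). The opening may run through a long-lived cation that escapes by 1,2-hydride shift or lowers the 3,4-trans selectivity. The Lewis acid may also cleave the mid–bottom interflavan bond. Fallback: setting out from 21, opening of the oxirane at the benzylic carbon with benzyl mercaptan and Et3N should give the storable 4-benzylsulfanyl-3-ol F3 (either C4 epimer serves). Thiophilic activation with AgBF4 in THF at 0 °C, as known for 4-thioflavans, should then release the C4 cation without any hard acid and let the tethered arene close ring C. The fallback rejoins the route at 22.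

**Further compounds**

F1 | step 15 | syn-3,4-diol of 20 (future top C2 R, C3 R, C4 S) | c9ccccc9COc1cc(OCc9ccccc9)cc(c1)O[C@H](c8ccc(OCc9ccccc9)c(OCc9ccccc9)c8)[C@H](O)[C@@H](O)c1c(OCc9ccccc9)cc(OCc9ccccc9)c2c1O[C@H](c8ccc(OCc9ccccc9)c(OCc9ccccc9)c8)[C@H](OC(=O)c7cc(OCc9ccccc9)c(OCc9ccccc9)c(OCc9ccccc9)c7)[C@H]2c1c(OCc9ccccc9)c(Br)c2O[C@H](c8ccc(OCc9ccccc9)c(OCc9ccccc9)c8)[C@@H](OCc9ccccc9)Cc2c1OCc9ccccc9
F2 | step 14 | 8-vinyl analogue of dimer 11 (vinyl at mid C8 in place of iodine) | C=Cc1c(OCc9ccccc9)cc(OCc9ccccc9)c2c1O[C@H](c8ccc(OCc9ccccc9)c(OCc9ccccc9)c8)[C@H](OC(=O)c7cc(OCc9ccccc9)c(OCc9ccccc9)c(OCc9ccccc9)c7)[C@H]2c1c(OCc9ccccc9)c(Br)c2O[C@H](c8ccc(OCc9ccccc9)c(OCc9ccccc9)c8)[C@@H](OCc9ccccc9)Cc2c1OCc9ccccc9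
F3 | step 16 | 4-benzylsulfanyl-3-ol from anti opening of 21 at C4 | c9ccccc9COc1cc(OCc9ccccc9)cc(c1)O[C@H](c8ccc(OCc9ccccc9)c(OCc9ccccc9)c8)[C@H](O)[C@H](SCc9ccccc9)c1c(OCc9ccccc9)cc(OCc9ccccc9)c2c1O[C@H](c8ccc(OCc9ccccc9)c(OCc9ccccc9)c8)[C@H](OC(=O)c7cc(OCc9ccccc9)c(OCc9ccccc9)c(OCc9ccccc9)c7)[C@H]2c1c(OCc9ccccc9)c(Br)c2O[C@H](c8ccc(OCc9ccccc9)c(OCc9ccccc9)c8)[C@@H](OCc9ccccc9)Cc2c1OCc9ccccc9
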